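At early times the green run shows no lag: the slope to 10.0 s equals the slope to 25.0 s within the scatter.

| flask | substrate | reagent in the second phase | protic impurity | remark | time | volume of the second phase over the first |
|---|---|---|---|---|---|---|
| green | 0.050 M | 0.045 M | 2.5 mM | the very flask that is asked about, followed so far |  |  |
| flask | 0.050 M | 0.0450 M | 2.50 mM |  | 2.5 min | 2.0 |

green run (percent of the substrate charged)

| time / s | product / % | substrate / % |
|---|---|---|
| 10.0 | 5.2 | 94.9 |
| 15.0 | 7.7 | 91.9 |
| 25.0 | 13.1 | 86.9 |
| 30.0 | 15.4 | 85.3 |
| 40.0 | 19.0 | 80.5 |
| 50.0 | 22.0 | 77.3 |
| 60.0 | 25.1 | 75.1 |

(each reading ± 0.3 percentage points)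

1. amount of product at 2.5 min, in percent of the substrate charged
2. the change that raises the amount of product at 2.5 min, in percent of the substrate charged most ("none" if none brings more than 2 percentage points) (gamma / theta / none)
3. amount of product at 2.5 min, in percent of the substrate charged, after theta

- in the second phase: reagent in the second phase; everything else is in the first
- charges count per volume of the first phase; a concentration in a rate is the amount of a species over the volume of its own phase; every rate counts per litre of the first phase
- the earlier runs hold the two phases in the same ratio of volumes as the flask asked about

Read in two halves, the product column gives the pseudo-first-order constant of substrate loss, taken as the logarithm of the unconverted fraction over time. The rows up to 30.0 s give 0.334 min⁻¹. The rows from there to 60.0 s give 0.244 min⁻¹, which is less. The logarithm already allows for lost substrate, so in the green run the reagent's power is fading. The reagent lifetime, the time in which this constant falls by the factor e, reads 94.6 s.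

Run back to a starting constant of 0.392 min⁻¹ and forward with that lifetime, the reckoning here gives 38.8 % at 2.5 min. With the constant taken as proportional to the reagent, doubling the reagent gives 62.6 % in this reckoning. This reckoning holds no term for the transfer coefficient, so theta is left near 38.8 % as a judgement.

The forecast gives 45 %, gamma and 47 % after theta, from a law that “fits with a nearly constant k”. Its yield stands above this reckoning.

The flask gives 37.0 %, gamma with a gain of 27 percentage points, and 37.9 % after theta. At 2.50 min it holds 0.0182 M of decomposed reagent beside 0.0185 M of product.

    reagent in the reaction phase ⇌ reagent in the second phase, rate k1*([reagent in the reaction phase] - [reagent in the second phase]/K1) per volume of the first phase (partition coefficient = 1.71, kL = 0.242 s⁻¹)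
    substrate + reagent in the reaction phase → product (k = 0.914 L mol⁻¹ s⁻¹)
    reagent in the reaction phase + protic impurity → quenched reagent (k = 6.78 L mol⁻¹ s⁻¹)
    reagent in the reaction phase → decomposed reagent (k = 0.0360 s⁻¹)

Run out to long times, the lifetime gives an estimate of 46.1 %, against 42.1 % at 25.0 min. As product, that estimate is a share of 54.2 % of the reagent net of the protic impurity.

In the neighbour flask with 0.20 M of substrate, the product path scales with substrate, so the reckoning shortens the lifetime to 36.0 s and puts the ratio of product path to other loss at 4.74, which gives 17.5 %. The computed neighbour gives 17.5 %.

All runs are calculated for an exercise; scatter was added.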